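**Assumption:** the target has no stereocentre and is achiral, so the drawn compound is the only stereoisomer and no enantiocontrol is needed; the hydroxyquinone rings are written in the tautomeric form of the given SMILES.

## Retrosynthetic overview

1. Target 11 ⇒ bis-hydroquinone 10 ⇒ heptaacetate 9 ⇒ bis-quinone 8 ⇒ mono-methyl ether 7: the two missing oxygens of each ring are added after O-methylation, the order proposed for related plant methoxy-hydroxyquinones.
2. 7 ⇒ mono-O-methylation of the symmetric bis(2-methylresorcinol) 6; the two OH groups of a ring are equivalent, so the OMe necessarily ends up next to the ring methyl.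
3. 6 ⇒ two-directional polyketide-type aldol cyclisation/aromatisation of the open-chain bis-triketone 4; rings A and B are formed together, in one operation.
4. 4 ⇒ dimethyl pentadecanedioate 2 (the diacid "starter"; its two carboxyl carbons become the chain-bearing ring carbons) plus two dianions of 3-methylpentane-2,4-dione 1 (the "extender").

## Route

Step 1
Reactants: 1 3-methylpentane-2,4-dione; 2 dimethyl pentadecanedioate
Product: 4 3,23-dimethylpentacosane-2,4,6,20,22,24-hexaone, via dilithio-3-methylpentane-2,4-dione 3 (not isolated)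
Conditions: 1 (4.4 equiv), LiN(iPr)2 (8.8 equiv), THF, 0 °C; then 2 (1 equiv), 0 °C → rt; cold 1 M HCl to pH 4
Reagents that add atoms: none
Why: Hauser–Harris terminal acylation (Claisen-type) of a β-diketone 1,3-dianion, which reacts only at its last-formed, most basic CH2 terminus; the second equivalent of dianion per ester deprotonates the triketone as it forms, which stops over-reaction.

Step 2
Reactants: 4 3,23-dimethylpentacosane-2,4,6,20,22,24-hexaone
Product: 6 5,5'-(tridecane-1,13-diyl)bis(2-methylbenzene-1,3-diol), via bis-aldol 5 (not isolated)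
Conditions: KOH (2 M aq)/THF, degassed, 0.01 M, Ar, rt → 50 °C; then 2 M HCl
Reagents that add atoms: none
Why: Proposed new method: a twofold intramolecular aldol condensation/aromatisation in which, at each end, the enolate of the free acetyl methyl (C1/C25) adds to the chain ketone (C6/C20) and loss of two waters gives the arene, the closest known reaction being Collie's base cyclisation of diacetylacetone to orcinol and the enzymatic parallel being the C–C ring closure of an alkylresorcinol synthase on its poly-β-keto chain; the C3 methyl makes the C4–C5–C6 diketonate the favoured monoanion, so the acetyl stays a free enolisable ketone, the competing C7→C2 closure needs the less populated anion and a methylene nucleophile and would give a crowded arene, the anionic state shields the chain from retro-Claisen cleavage, and high dilution suppresses intermolecular aldol.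

Step 3
Reactants: 6 5,5'-(tridecane-1,13-diyl)bis(2-methylbenzene-1,3-diol)
Product: 7 5-[13-(3-hydroxy-5-methoxy-4-methylphenyl)tridecyl]-2-methylbenzene-1,3-diol
Conditions: MeI (1.0 equiv), K2CO3 (1.0 equiv), acetone, 56 °C; chromatography, recovered 6 recycled
Reagents that add atoms: iodomethane, CI
Why: Williamson ether synthesis on four equivalent phenols, so any single methylation gives the same product (statistical, about 35–40 % per pass), which separates easily from the tetraol and the dimethyl ethers.

Step 4
Reactants: 7 5-[13-(3-hydroxy-5-methoxy-4-methylphenyl)tridecyl]-2-methylbenzene-1,3-diol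
Product: 8 2-hydroxy-3-methyl-6-[13-(5-methoxy-4-methyl-3,6-dioxocyclohexa-1,4-dien-1-yl)tridecyl]cyclohexa-2,5-diene-1,4-dione
Conditions: (KSO3)2NO (Fremy's salt, 5 equiv), KH2PO4 (aq), acetone/H2O, rt
Reagents that add atoms: potassium nitrosodisulfonate, [K+].[K+].[O]N(S(=O)(=O)[O-])S(=O)(=O)[O-]
Why: Teuber oxidation, in which each ring has a free position para to a phenolic OH, so the phenol ether ring gives the 2-methoxy-p-quinone and the resorcinol ring the 2-hydroxy-p-quinone, leaving one ring C–H next to the chain on each ring.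

Step 5
Reactants: 8 2-hydroxy-3-methyl-6-[13-(5-methoxy-4-methyl-3,6-dioxocyclohexa-1,4-dien-1-yl)tridecyl]cyclohexa-2,5-diene-1,4-dione
Product: 9 3-[13-(2,3,5,6-tetraacetoxy-4-methylphenyl)tridecyl]-5-methoxy-6-methylbenzene-1,2,4-triyl triacetate
Conditions: Ac2O, BF3·OEt2 (cat.), 40 °C
Reagents that add atoms: acetic anhydride, CC(=O)OC(C)=O
Why: Thiele–Winter acetoxylation, in which the hydroxyquinone is O-acetylated and acetate then adds in conjugate fashion to the only free ring position of each quinone, which is also the electronically normal position for a 2-alkoxyquinone, with in situ acetylation of the resulting hydroquinones.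

Step 6
Reactants: 9 3-[13-(2,3,5,6-tetraacetoxy-4-methylphenyl)tridecyl]-5-methoxy-6-methylbenzene-1,2,4-triyl triacetate
Product: 11 2-hydroxy-3-[13-(2,5-dihydroxy-4-methyl-3,6-dioxocyclohexa-1,4-dien-1-yl)tridecyl]-5-methoxy-6-methylcyclohexa-2,5-diene-1,4-dione (target), via heptahydroxy bis-hydroquinone 10 (not isolated)
Conditions: HCl (cat.), MeOH, Ar, 50 °C; evaporate; then EtOAc/H2O, air (O2), rt
Reagents that add atoms: none
Why: Acid-catalysed transesterification removes the seven aryl acetates without touching the aryl methyl ether, and autoxidation of the electron-rich hydroxyhydroquinone rings gives the two p-quinones, the OMe staying on its carbon next to the ring methyl.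

## Compound list

1 | 3-methylpentane-2,4-dione | CC(=O)C(C)C(C)=O | starting material
2 | dimethyl pentadecanedioate | COC(=O)CCCCCCCCCCCCCC(=O)OC | starting material
3 | dilithio-3-methylpentane-2,4-dione (1,3-dianion of 1) | [Li+].[Li+].[CH2-]C(=O)[C-](C)C(C)=O | intermediate
4 | 3,23-dimethylpentacosane-2,4,6,20,22,24-hexaone (keto form; C3 and C23 enolisable, no fixed configuration) | CC(=O)C(C)C(=O)CC(=O)CCCCCCCCCCCCCC(=O)CC(=O)C(C)C(C)=O | intermediate
5 | 5,5'-(tridecane-1,13-diyl)bis(5-hydroxy-2-methylcyclohexane-1,3-dione) (isomer mixture, no configuration defined) | CC1C(=O)CC(O)(CC1=O)CCCCCCCCCCCCCC1(O)CC(=O)C(C)C(=O)C1 | intermediate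
6 | 5,5'-(tridecane-1,13-diyl)bis(2-methylbenzene-1,3-diol) | Cc1c(O)cc(CCCCCCCCCCCCCc2cc(O)c(C)c(O)c2)cc1O | intermediate
7 | 5-[13-(3-hydroxy-5-methoxy-4-methylphenyl)tridecyl]-2-methylbenzene-1,3-diol | COc1cc(CCCCCCCCCCCCCc2cc(O)c(C)c(O)c2)cc(O)c1C | intermediate
8 | 2-hydroxy-3-methyl-6-[13-(5-methoxy-4-methyl-3,6-dioxocyclohexa-1,4-dien-1-yl)tridecyl]cyclohexa-2,5-diene-1,4-dione | COC1=C(C)C(=O)C=C(CCCCCCCCCCCCCC2=CC(=O)C(C)=C(O)C2=O)C1=O | intermediate
9 | 3-[13-(2,3,5,6-tetraacetoxy-4-methylphenyl)tridecyl]-5-methoxy-6-methylbenzene-1,2,4-triyl triacetate | COc1c(C)c(OC(C)=O)c(OC(C)=O)c(CCCCCCCCCCCCCc2c(OC(C)=O)c(OC(C)=O)c(C)c(OC(C)=O)c2OC(C)=O)c1OC(C)=O | intermediate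
10 | 3-[13-(2,3,5,6-tetrahydroxy-4-methylphenyl)tridecyl]-5-methoxy-6-methylbenzene-1,2,4-triol | COc1c(C)c(O)c(O)c(CCCCCCCCCCCCCc2c(O)c(O)c(C)c(O)c2O)c1O | intermediate
11 | 2-hydroxy-3-[13-(2,5-dihydroxy-4-methyl-3,6-dioxocyclohexa-1,4-dien-1-yl)tridecyl]-5-methoxy-6-methylcyclohexa-2,5-diene-1,4-dione | COC1=C(C)C(=O)C(O)=C(CCCCCCCCCCCCCC2=C(O)C(=O)C(C)=C(O)C2=O)C1=O | target

## Summary

Total step count: 6. Longest linear sequence: 6 steps (1 and 2 → 11).

**Steps most likely to fail**

Step 2 (double cyclisation; wrong-way closure, chain cleavage or oligomerisation are possible). The fallback sets out from 4 and comes back at 6. Compound 4 is treated with excess LiN(iPr)2 in THF at 0 °C to form the trianion at each end, and CO2 carboxylates both terminal methyl groups to give 4,24-dimethyl-3,5,7,21,23,25-hexaoxoheptacosanedioic acid F3. In aqueous buffer at pH 8–9 the carboxyl-activated C2 methylene of each end closes onto the C7 ketone, which fixes the regiochemistry, and gives 6,6'-(tridecane-1,13-diyl)bis(2,4-dihydroxy-3-methylbenzoic acid) F4. Heating F4 in DMF at 130 °C removes both carboxyl groups and delivers 6.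

Step 5 (Thiele–Winter acetoxylation of trisubstituted, donor-bearing quinones can be sluggish). The fallback sets out from 7, replaces steps 4 and 5, and comes back at 10. Compound 7 is formylated at all four free ring positions by a Duff reaction (hexamethylenetetramine, CF3CO2H, reflux) to give 4-hydroxy-6-methoxy-5-methyl-2-[13-(2,6-diformyl-3,5-dihydroxy-4-methylphenyl)tridecyl]benzene-1,3-dicarbaldehyde F5. Dakin oxidation (H2O2, B(OH)3, cat. H2SO4, THF, Ar) turns the four formyl groups, each ortho or para to an oxygen substituent, into hydroxyls and gives 10, which is oxidised in air as in step 6 to 11.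

Step 1 (twofold acylation with an enolisable diester; proton transfer and Claisen self-condensation can lower the yield). The fallback sets out from 2 and comes back at 4. Compound 2 is reduced with iBu2AlH (toluene, −78 °C) to pentadecanedial F1. Aldol addition of dianion 3 (THF, −78 °C) to both aldehyde groups gives 6,20-dihydroxy-3,23-dimethylpentacosane-2,4,22,24-tetraone F2 as a mixture of diastereomers, and Dess–Martin periodinane (CH2Cl2, rt) oxidises both carbinols to return to 4.

## Further compounds

F1 | step 1 | pentadecanedial | O=CCCCCCCCCCCCCCC=O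
F2 | step 1 | 6,20-dihydroxy-3,23-dimethylpentacosane-2,4,22,24-tetraone (mixture of diastereomers, no configuration defined) | CC(=O)C(C)C(=O)CC(O)CCCCCCCCCCCCCC(O)CC(=O)C(C)C(C)=O
F3 | step 2 | 4,24-dimethyl-3,5,7,21,23,25-hexaoxoheptacosanedioic acid | OC(=O)CC(=O)C(C)C(=O)CC(=O)CCCCCCCCCCCCCC(=O)CC(=O)C(C)C(=O)CC(=O)O
F4 | step 2 | 6,6'-(tridecane-1,13-diyl)bis(2,4-dihydroxy-3-methylbenzoic acid) | Cc1c(O)cc(CCCCCCCCCCCCCc2cc(O)c(C)c(O)c2C(=O)O)c(C(=O)O)c1O
F5 | step 5 | 4-hydroxy-6-methoxy-5-methyl-2-[13-(2,6-diformyl-3,5-dihydroxy-4-methylphenyl)tridecyl]benzene-1,3-dicarbaldehyde | COc1c(C)c(O)c(C=O)c(CCCCCCCCCCCCCc2c(C=O)c(O)c(C)c(O)c2C=O)c1C=O
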